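## Retrosynthetic overview

1. The target comes from global desilylation of a penta-silyl ether. Its all-cis oxolane (ring C, closed last) is formed by the C7 hydroxyl displacing a C9' tosylate, which breaks no bond at a stereocentre. The open chain comes from an auxiliary-controlled anti-aldol (C7–C8 bond) between a bis(dihydrobenzofuran) aldehyde and a (3R)-3-arylmethyl-4-pivaloyloxybutanoyl oxazolidinone.
2. Each trans-dihydrobenzofuran comes from acid-mediated closure of a 2-(2-hydroxyaryl)-1-arylpropane-1,3-diol, made by an Evans syn aldol (the key C–C bond) of an N-arylacetyl oxazolidinone with an aryl aldehyde. The methyl ester para to the new ring oxygen is then converted into the aldehyde for the next aldol.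
3. Both arylacetyl imides come from one arylacetyl chloride made from methyl vanillate (O-allylation, Claisen rearrangement, benzylation, oxidative cleavage, chlorination). Enantiomeric auxiliaries are used because the two coumaran units have opposite absolute configuration.
4. The butanoyl imide comes from dihydroferulic acid by Evans alkylation with tert-butyl bromoacetate, reduction, pivaloylation, ester cleavage and attachment of a second auxiliary.
5. Ring order: furan ring of unit B (next to the terminal guaiacyl ring), then furan ring of unit A, then oxolane ring C.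

Assumption: the SMILES is taken literally, i.e. an all-cis (2R,3R,4R) oxolane, a (2R,3S) coumaran (unit A) and a (2S,3R) coumaran (unit B).

Abbreviations used in names:
- TIPSO = triisopropylsilyloxy; Piv = pivaloyl.
- Ar = 3-methoxy-4-(TIPSO)phenyl.
- unit B = (2S,3R)-2-Ar-7-methoxy-3-(TIPSO-methyl)-2,3-dihydro-1-benzofuran-5-yl.
- unit AB = (2R,3S)-7-methoxy-2-(unit B)-3-(TIPSO-methyl)-2,3-dihydro-1-benzofuran-5-yl.
- Locants for the last part: C7 = carbinol carbon bearing unit AB; C8 = next carbon, bearing C9H2O; C8' = carbon bearing the Ar-CH2 group; C9' = its CH2O carbon.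

## Route

Step 1
Reactants: 1 methyl vanillate (methyl 4-hydroxy-3-methoxybenzoate); 2 allyl bromide
Product: 3 methyl 4-(allyloxy)-3-methoxybenzoate
Conditions: K2CO3 (1.5 equiv), acetone, reflux
Reagents that add atoms: none
Why: Williamson ether synthesis, the phenoxide displacing bromide from the allylic halide by SN2.

Step 2
Reactants: 3 methyl 4-(allyloxy)-3-methoxybenzoate
Product: 4 methyl 3-allyl-4-hydroxy-5-methoxybenzoate
Conditions: N,N-diethylaniline, 200 °C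
Reagents that add atoms: none
Why: Aromatic Claisen rearrangement ([3,3]-sigmatropic shift, then tautomerisation) delivers the allyl group to the only free ortho position.

Step 3
Reactants: 4 methyl 3-allyl-4-hydroxy-5-methoxybenzoate
Product: 5 methyl 3-allyl-4-(benzyloxy)-5-methoxybenzoate
Conditions: BnBr (1.2 equiv), K2CO3 (2 equiv), DMF, 60 °C
Reagents that add atoms: benzyl bromide, BrCc1ccccc1
Why: Williamson benzylation masks the phenol that later becomes a furan-ring oxygen.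

Step 4
Reactants: 5 methyl 3-allyl-4-(benzyloxy)-5-methoxybenzoate
Product: 6 methyl 4-(benzyloxy)-3-methoxy-5-(2-oxoethyl)benzoate
Conditions: OsO4 (2 mol %), NaIO4 (4 equiv), 2,6-lutidine (2 equiv), dioxane/H2O 3:1, rt; crude used at once
Reagents that add atoms: osmium tetroxide (OsO4), O=[Os](=O)(=O)=O; sodium periodate (NaIO4), [Na+].[O-]I(=O)(=O)=O
Why: Lemieux–Johnson oxidative cleavage (dihydroxylation then periodate glycol fission) shortens the allyl group to the arylacetaldehyde without touching arene, ester or benzyl ether.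

Step 5
Reactants: 6 methyl 4-(benzyloxy)-3-methoxy-5-(2-oxoethyl)benzoate
Product: 7 [2-(benzyloxy)-3-methoxy-5-(methoxycarbonyl)phenyl]acetic acid
Conditions: NaClO2 (3 equiv), NaH2PO4 (3 equiv), 2-methyl-2-butene (10 equiv), t-BuOH/H2O, 0 °C → rt
Reagents that add atoms: sodium chlorite (NaClO2), [Na+].[O-]Cl=O
Why: Pinnick oxidation converts the enolisable aldehyde to the acid under buffered conditions, with the alkene scavenging hypochlorous acid.

Step 6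
Reactants: 7 [2-(benzyloxy)-3-methoxy-5-(methoxycarbonyl)phenyl]acetic acid
Product: 8 [2-(benzyloxy)-3-methoxy-5-(methoxycarbonyl)phenyl]acetyl chloride
Conditions: (COCl)2 (1.3 equiv), DMF (2 mol %), CH2Cl2, 0 °C → rt; evaporated, crude taken up in THF, divided in two portions and used the same day
Reagents that add atoms: oxalyl chloride, ClC(=O)C(=O)Cl
Why: DMF-catalysed chlorination through the Vilsmeier chloroiminium salt (nucleophilic acyl substitution) gives the acid chloride with only gaseous by-products and leaves the methyl ester and benzyl ether untouched.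

Step 7
Reactants: 8 [2-(benzyloxy)-3-methoxy-5-(methoxycarbonyl)phenyl]acetyl chloride; 9 (S)-4-benzyl-1,3-oxazolidin-2-one
Product: 10 (4S)-4-benzyl-3-{[2-(benzyloxy)-3-methoxy-5-(methoxycarbonyl)phenyl]acetyl}-1,3-oxazolidin-2-one
Conditions: 9 (1.0 equiv), n-BuLi (1.0 equiv), THF, −78 °C, 20 min; then 8 (1.1 equiv) in THF, −78 → 0 °C; sat. aq. NH4Cl
Reagents that add atoms: none
Why: Classical Evans N-acylation: the lithium salt of the oxazolidinone attacks the acid chloride at −78 °C far faster than it deprotonates the arylacetyl α-position or attacks the methyl benzoate.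

Step 8
Reactants: 8 [2-(benzyloxy)-3-methoxy-5-(methoxycarbonyl)phenyl]acetyl chloride; 11 (R)-4-benzyl-1,3-oxazolidin-2-one
Product: 12 (4R)-4-benzyl-3-{[2-(benzyloxy)-3-methoxy-5-(methoxycarbonyl)phenyl]acetyl}-1,3-oxazolidin-2-one
Conditions: 11 (1.0 equiv), n-BuLi (1.0 equiv), THF, −78 °C, 20 min; then 8 (1.1 equiv) in THF, −78 → 0 °C; sat. aq. NH4Cl
Reagents that add atoms: none
Why: Same N-acylation of the lithiated oxazolidinone by the acid chloride, giving the enantiomeric imide needed for the coumaran of opposite configuration.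

Step 9
Reactants: 13 vanillin
Product: 14 3-methoxy-4-(TIPSO)benzaldehyde (Ar-CHO)
Conditions: TIPSCl (1.2 equiv), imidazole (2.5 equiv), DMF, rt
Reagents that add atoms: triisopropylsilyl chloride, CC(C)[Si](Cl)(C(C)C)C(C)C
Why: Imidazole-mediated O-silylation gives a phenol ether that survives all later steps and is removed by fluoride at the end.

Step 10
Reactants: 10 (4S)-arylacetyl imide; 14 3-methoxy-4-(TIPSO)benzaldehyde
Product: 15 (4S)-4-benzyl-3-[(2S,3S)-3-Ar-2-[2-(benzyloxy)-3-methoxy-5-(methoxycarbonyl)phenyl]-3-hydroxypropanoyl]-1,3-oxazolidin-2-one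
Conditions: 10, Bu2BOTf (1.2 equiv), i-Pr2NEt (1.4 equiv), CH2Cl2, −78 → 0 °C; 14 (1.1 equiv), −78 → 0 °C; pH 7 buffer, MeOH, 30% H2O2, 0 °C
Reagents that add atoms: none
Why: Evans syn aldol: the Z-boron enolate reacts through a chair Zimmerman–Traxler transition state on the face away from the auxiliary benzyl group, giving the (2S,3S) adduct whose α-centre becomes C3 (R) of unit B.

Step 11
Reactants: 15 syn-aldol adduct
Product: 16 methyl 3-[(1S,2R)-1-Ar-1,3-dihydroxypropan-2-yl]-4-(benzyloxy)-5-methoxybenzoate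
Conditions: LiBH4 (2 equiv), MeOH (2 equiv), THF, 0 °C
Reagents that add atoms: none
Why: Reductive cleavage of the activated imide carbonyl by LiBH4 is much faster than reduction of the electron-rich methyl benzoate and leaves both stereocentres untouched.

Step 12
Reactants: 16 benzyl ether diol
Product: 17 methyl 3-[(1S,2R)-1-Ar-1,3-dihydroxypropan-2-yl]-4-hydroxy-5-methoxybenzoate
Conditions: H2 (1 atm), 10% Pd/C, EtOAc, rt
Reagents that add atoms: none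
Why: Catalytic hydrogenolysis cleaves the aryl benzyl ether rapidly under neutral conditions, under which the benzylic alcohol, ester and silyl ether persist.

Step 13
Reactants: 17 phenol diol
Product: 18 methyl (2S,3R)-2-Ar-3-(hydroxymethyl)-7-methoxy-2,3-dihydro-1-benzofuran-5-carboxylate
Conditions: BF3·OEt2 (0.3 equiv), CH2Cl2, −20 → 0 °C
Reagents that add atoms: none
Why: SN1 dehydrative cyclisation: the benzylic cation stabilised by the para-silyloxy group is captured 5-exo by the phenol, and C2 ends up trans to the fixed C3 centre (kinetically preferred and reinforced by reversible re-ionisation).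

Step 14
Reactants: 18 dihydrobenzofuran alcohol
Product: 19 methyl (2S,3R)-2-Ar-7-methoxy-3-(TIPSO-methyl)-2,3-dihydro-1-benzofuran-5-carboxylate
Conditions: TIPSCl (1.3 equiv), imidazole (3 equiv), 4-(dimethylamino)pyridine (0.1 equiv), DMF, rt
Reagents that add atoms: triisopropylsilyl chloride, CC(C)[Si](Cl)(C(C)C)C(C)C
Why: O-silylation of the primary alcohol gives an ether robust enough for the second Lewis-acid cyclisation.

Step 15
Reactants: 19 silyl ether ester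
Product: 20 [(2S,3R)-2-Ar-7-methoxy-3-(TIPSO-methyl)-2,3-dihydro-1-benzofuran-5-yl]methanol (unit B–CH2OH)
Conditions: i-Bu2AlH (2.5 equiv), CH2Cl2, −78 °C; Rochelle salt work-up
Reagents that add atoms: none
Why: Hydride reduction of the methyl ester to the benzylic alcohol leaves silyl ethers and the coumaran untouched.

Step 16
Reactants: 20 unit B–CH2OH
Product: 21 (2S,3R)-2-Ar-7-methoxy-3-(TIPSO-methyl)-2,3-dihydro-1-benzofuran-5-carbaldehyde (unit B–CHO)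
Conditions: MnO2 (15 equiv), CH2Cl2, rt
Reagents that add atoms: none
Why: MnO2 oxidation is selective for the benzylic alcohol and stops at the aldehyde.

Step 17
Reactants: 12 (4R)-arylacetyl imide; 21 unit B–CHO
Product: 22 (4R)-4-benzyl-3-[(2R,3R)-2-[2-(benzyloxy)-3-methoxy-5-(methoxycarbonyl)phenyl]-3-hydroxy-3-(unit B)propanoyl]-1,3-oxazolidin-2-one
Conditions: 12 (1.3 equiv), Bu2BOTf (1.5 equiv), i-Pr2NEt (1.8 equiv), CH2Cl2, −78 → 0 °C; 21, −78 → 0 °C; pH 7 buffer, MeOH, 30% H2O2, 0 °C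
Reagents that add atoms: none
Why: Second Evans syn aldol: the (R)-auxiliary gives the mirror-image sense, (2R,3R), so the α-centre becomes C3 (S) of unit A under reagent control.

Step 18
Reactants: 22 syn-aldol adduct
Product: 23 methyl 4-(benzyloxy)-3-[(1R,2S)-1,3-dihydroxy-1-(unit B)propan-2-yl]-5-methoxybenzoate
Conditions: LiBH4 (2 equiv), MeOH (2 equiv), THF, 0 °C
Reagents that add atoms: none
Why: Chemoselective LiBH4 reductive removal of the auxiliary, as in step 11.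

Step 19
Reactants: 23 benzyl ether diol
Product: 24 methyl 3-[(1R,2S)-1,3-dihydroxy-1-(unit B)propan-2-yl]-4-hydroxy-5-methoxybenzoate
Conditions: H2 (1 atm), 10% Pd/C, EtOAc, rt, stopped at full conversion
Reagents that add atoms: none
Why: Hydrogenolysis of the aryl benzyl ether is far faster than cleavage of the cyclic benzylic C–O bond of unit B or of the benzylic alcohol.

Step 20
Reactants: 24 phenol diol
Product: 25 methyl (2R,3S)-3-(hydroxymethyl)-7-methoxy-2-(unit B)-2,3-dihydro-1-benzofuran-5-carboxylate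
Conditions: BF3·OEt2 (0.3 equiv), CH2Cl2, −20 → 0 °C
Reagents that add atoms: none
Why: Same SN1 dehydrative cyclisation, the cation now stabilised by the ring oxygen of unit B; the new C2 centre is set trans to C3, giving (2R,3S).

Step 21
Reactants: 25 bis(dihydrobenzofuran) alcohol
Product: 26 methyl (2R,3S)-7-methoxy-2-(unit B)-3-(TIPSO-methyl)-2,3-dihydro-1-benzofuran-5-carboxylate (unit AB–CO2Me)
Conditions: TIPSCl (1.3 equiv), imidazole (3 equiv), 4-(dimethylamino)pyridine (0.1 equiv), DMF, rt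
Reagents that add atoms: triisopropylsilyl chloride, CC(C)[Si](Cl)(C(C)C)C(C)C
Why: O-silylation of the primary alcohol.

Step 22
Reactants: 26 unit AB–CO2Me
Product: 27 unit AB–CH2OH
Conditions: i-Bu2AlH (2.5 equiv), CH2Cl2, −78 °C; Rochelle salt work-up
Reagents that add atoms: none
Why: Hydride reduction of the ester to the benzylic alcohol.

Step 23
Reactants: 27 unit AB–CH2OH
Product: 28 unit AB–CHO
Conditions: MnO2 (15 equiv), CH2Cl2, rt
Reagents that add atoms: none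
Why: Selective MnO2 oxidation of the benzylic alcohol to the aldehyde.

Step 24
Reactants: 29 dihydroferulic acid (3-(4-hydroxy-3-methoxyphenyl)propanoic acid)
Product: 31 3-Ar-propanoic acid, via bis-TIPS derivative 30 (not isolated)
Conditions: TIPSCl (2.3 equiv), imidazole (5 equiv), DMF, rt; then K2CO3 (1.5 equiv), THF/MeOH/H2O, rt, 1 h; 1 M HCl to pH 4
Reagents that add atoms: triisopropylsilyl chloride, CC(C)[Si](Cl)(C(C)C)C(C)C
Why: Exhaustive silylation followed by selective hydrolysis of the much more labile silyl ester leaves the aryl silyl ether in place.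

Step 25
Reactants: 31 3-Ar-propanoic acid; 9 (S)-4-benzyl-1,3-oxazolidin-2-one
Product: 33 (4S)-4-benzyl-3-(3-Ar-propanoyl)-1,3-oxazolidin-2-one, via mixed pivalic anhydride 32 (not isolated)
Conditions: PivCl (1.05 equiv), Et3N (2.5 equiv), THF, −20 °C; then LiCl (1.2 equiv), 9 (1.0 equiv), −20 °C → rt
Reagents that add atoms: none
Why: Mixed-anhydride N-acylation of the oxazolidinone (LiCl/Et3N protocol) needs no strong base or acid chloride and so spares the aryl silyl ether.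

Step 26
Reactants: 33 (4S)-propanoyl imide; 34 tert-butyl bromoacetate
Product: 35 tert-butyl (3R)-4-[(4S)-4-benzyl-2-oxo-1,3-oxazolidin-3-yl]-3-(Ar-methyl)-4-oxobutanoate
Conditions: NaN(SiMe3)2 (1.1 equiv), THF, −78 °C; 34 (2 equiv), −78 → −40 °C
Reagents that add atoms: none
Why: Evans asymmetric alkylation: the chelated Z-sodium enolate is alkylated on the face opposite the auxiliary benzyl group, setting the future C8' as R.

Step 27
Reactants: 35 alkylated imide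
Product: 36 tert-butyl (3R)-4-hydroxy-3-(Ar-methyl)butanoate
Conditions: LiBH4 (1.5 equiv), MeOH (1.5 equiv), Et2O/THF, 0 °C; used promptly
Reagents that add atoms: none
Why: LiBH4 cleaves the imide reductively while the hindered tert-butyl ester is inert, and the stereocentre is not enolisable under these conditions.

Step 28
Reactants: 36 hydroxy ester
Product: 37 tert-butyl (3R)-3-(Ar-methyl)-4-(pivaloyloxy)butanoate
Conditions: PivCl (1.3 equiv), pyridine (3 equiv), 4-(dimethylamino)pyridine (0.1 equiv), CH2Cl2, 0 °C → rt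
Reagents that add atoms: pivaloyl chloride, CC(C)(C)C(=O)Cl
Why: O-acylation blocks lactonisation and marks C9'-O with a group that survives LiBH4 and silylation but is removed by i-Bu2AlH.

Step 29
Reactants: 37 pivalate tert-butyl ester
Product: 38 (3R)-3-(Ar-methyl)-4-(pivaloyloxy)butanoic acid
Conditions: CF3CO2H/CH2Cl2 1:4, Et3SiH (2.5 equiv), 0 °C → rt
Reagents that add atoms: none
Why: Acidolysis of the tert-butyl ester (alkyl–oxygen cleavage), with the silane reducing the tert-butyl cation so that it cannot alkylate the electron-rich ring.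

Step 30
Reactants: 38 pivaloyloxy acid; 11 (R)-4-benzyl-1,3-oxazolidin-2-one
Product: 40 (4R)-4-benzyl-3-[(3R)-3-(Ar-methyl)-4-(pivaloyloxy)butanoyl]-1,3-oxazolidin-2-one, via mixed pivalic anhydride 39 (not isolated)
Conditions: PivCl (1.05 equiv), Et3N (2.5 equiv), THF, −20 °C; then LiCl (1.2 equiv), 11 (1.0 equiv), −20 °C → rt
Reagents that add atoms: none
Why: Mixed-anhydride N-acylation under mild base installs the auxiliary that will control C7 and C8 without disturbing the pivalate or the silyl ether.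

Step 31
Reactants: 40 (4R)-butanoyl imide; 28 unit AB–CHO
Product: 42 (4R)-4-benzyl-3-[(2S,3R)-3-hydroxy-3-(unit AB)-2-[(2R)-1-Ar-3-(pivaloyloxy)propan-2-yl]propanoyl]-1,3-oxazolidin-2-one, via trimethylsilyl aldol ether 41 (not isolated)
Conditions: 40 (1.3 equiv), MgCl2 (0.2 equiv), Et3N (2.5 equiv), Me3SiCl (2.0 equiv), EtOAc, rt, 36 h; then 1 M HCl/THF 1:5, 0 °C, 15 min
Reagents that add atoms: none
Why: Evans MgCl2-catalysed direct anti-aldol: the chelated Z-magnesium enolate is attacked through a boat transition state on the face opposite the auxiliary benzyl group (same sense as Evans alkylation), giving the (2S,3R) anti adduct, i.e. C8 and C7 as required, with silylation of the aldolate turning over the magnesium.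

Step 32
Reactants: 42 anti-aldol adduct
Product: 43 (2R,3R,4R)-4-hydroxy-3-(hydroxymethyl)-4-(unit AB)-2-(Ar-methyl)butyl pivalate
Conditions: LiBH4 (2 equiv), MeOH (2 equiv), THF, 0 °C
Reagents that add atoms: none
Why: Chemoselective LiBH4 reductive cleavage of the imide; the hindered pivalate is not reduced at 0 °C.

Step 33
Reactants: 43 diol pivalate
Product: 44 (2R,3R,4R)-4-hydroxy-4-(unit AB)-2-(Ar-methyl)-3-(TIPSO-methyl)butyl pivalate
Conditions: TIPSCl (1.2 equiv), imidazole (2.5 equiv), CH2Cl2, 0 °C → rt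
Reagents that add atoms: triisopropylsilyl chloride, CC(C)[Si](Cl)(C(C)C)C(C)C
Why: Steric selection in silylation: the bulky silyl chloride reacts with the primary C9 alcohol and leaves the hindered secondary benzylic C7 alcohol free.

Step 34
Reactants: 44 silyl ether pivalate
Product: 45 (1R,2R,3R)-1-(unit AB)-3-(Ar-methyl)-2-(TIPSO-methyl)butane-1,4-diol
Conditions: i-Bu2AlH (3.5 equiv), CH2Cl2, −78 °C; Rochelle salt work-up
Reagents that add atoms: none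
Why: Reductive cleavage of the pivalate frees only the C9' alcohol under non-basic, non-acidic conditions.

Step 35
Reactants: 45 1,4-diol
Product: 47 (2R,3R,4R)-2-(unit AB)-4-(Ar-methyl)-3-(TIPSO-methyl)oxolane, via primary tosylate 46 (not isolated)
Conditions: TsCl (1.1 equiv), Et3N (1.5 equiv), 4-(dimethylamino)pyridine (0.1 equiv), CH2Cl2, 0 °C; then THF, NaH (4 equiv), 0 °C → rt
Reagents that add atoms: none
Why: Selective sulfonylation of the primary alcohol, then intramolecular Williamson etherification (5-exo-tet SN2 at C9'), which breaks no bond at C7, C8 or C8', so the (7R,8R,8'R) chain maps onto the all-cis (2R,3R,4R) ring.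

Step 36
Reactants: 47 penta-silyl ether
Product: 48 target, (2R,3R,4R)-oxolane carrying the 4-hydroxy-3-methoxybenzyl group, CH2OH and the (2R,3S)/(2S,3R) bis(dihydrobenzofuran) unit (CNP0395728.1)
Conditions: Bu4NF (10 equiv), AcOH (10 equiv), THF, 0 °C → rt
Reagents that add atoms: none
Why: Fluoride-mediated desilylation (strong Si–F bond) removes the two aryl and three alkyl silyl ethers; the acetic acid buffer keeps the benzylic ether stereocentres from ring-opening via quinone methides.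

## Compound list

1 | methyl vanillate | COC(=O)c1ccc(O)c(OC)c1 | starting material
2 | allyl bromide | C=CCBr | starting material
3 | methyl 4-(allyloxy)-3-methoxybenzoate | COC(=O)c1ccc(OCC=C)c(OC)c1 | intermediate
4 | methyl 3-allyl-4-hydroxy-5-methoxybenzoate | COC(=O)c1cc(CC=C)c(O)c(OC)c1 | intermediate
5 | methyl 3-allyl-4-(benzyloxy)-5-methoxybenzoate | COC(=O)c1cc(CC=C)c(OCc2ccccc2)c(OC)c1 | intermediate
6 | methyl 4-(benzyloxy)-3-methoxy-5-(2-oxoethyl)benzoate | COC(=O)c1cc(CC=O)c(OCc2ccccc2)c(OC)c1 | intermediate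
7 | [2-(benzyloxy)-3-methoxy-5-(methoxycarbonyl)phenyl]acetic acid | COC(=O)c1cc(CC(=O)O)c(OCc2ccccc2)c(OC)c1 | intermediate
8 | [2-(benzyloxy)-3-methoxy-5-(methoxycarbonyl)phenyl]acetyl chloride | COC(=O)c1cc(CC(=O)Cl)c(OCc2ccccc2)c(OC)c1 | intermediate
9 | (S)-4-benzyl-1,3-oxazolidin-2-one | O=C1N[C@@H](Cc2ccccc2)CO1 | starting material
10 | (4S)-4-benzyl-3-{[2-(benzyloxy)-3-methoxy-5-(methoxycarbonyl)phenyl]acetyl}-1,3-oxazolidin-2-one | COC(=O)c1cc(CC(=O)N2[C@@H](Cc3ccccc3)COC2=O)c(OCc2ccccc2)c(OC)c1 | intermediate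
11 | (R)-4-benzyl-1,3-oxazolidin-2-one | O=C1N[C@H](Cc2ccccc2)CO1 | starting material
12 | (4R)-4-benzyl-3-{[2-(benzyloxy)-3-methoxy-5-(methoxycarbonyl)phenyl]acetyl}-1,3-oxazolidin-2-one | COC(=O)c1cc(CC(=O)N2[C@H](Cc3ccccc3)COC2=O)c(OCc2ccccc2)c(OC)c1 | intermediate
13 | vanillin | COc1cc(C=O)ccc1O | starting material
14 | 3-methoxy-4-(triisopropylsilyloxy)benzaldehyde | COc1cc(C=O)ccc1O[Si](C(C)C)(C(C)C)C(C)C | intermediate
15 | (4S)-4-benzyl-3-[(2S,3S)-3-Ar-2-[2-(benzyloxy)-3-methoxy-5-(methoxycarbonyl)phenyl]-3-hydroxypropanoyl]-1,3-oxazolidin-2-one | O=C(N1[C@@H](Cc2ccccc2)COC1=O)[C@@H](c1cc(C(=O)OC)cc(OC)c1OCc1ccccc1)[C@H](O)c1ccc(O[Si](C(C)C)(C(C)C)C(C)C)c(OC)c1 | intermediate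
16 | methyl 3-[(1S,2R)-1-Ar-1,3-dihydroxypropan-2-yl]-4-(benzyloxy)-5-methoxybenzoate | OC[C@@H](c1cc(C(=O)OC)cc(OC)c1OCc1ccccc1)[C@H](O)c1ccc(O[Si](C(C)C)(C(C)C)C(C)C)c(OC)c1 | intermediate
17 | methyl 3-[(1S,2R)-1-Ar-1,3-dihydroxypropan-2-yl]-4-hydroxy-5-methoxybenzoate | OC[C@@H](c1cc(C(=O)OC)cc(OC)c1O)[C@H](O)c1ccc(O[Si](C(C)C)(C(C)C)C(C)C)c(OC)c1 | intermediate
18 | methyl (2S,3R)-2-Ar-3-(hydroxymethyl)-7-methoxy-2,3-dihydro-1-benzofuran-5-carboxylate | COC(=O)c1cc(OC)c2c(c1)[C@H](CO)[C@@H](c1ccc(O[Si](C(C)C)(C(C)C)C(C)C)c(OC)c1)O2 | intermediate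
19 | methyl (2S,3R)-2-Ar-7-methoxy-3-(TIPSO-methyl)-2,3-dihydro-1-benzofuran-5-carboxylate | COC(=O)c1cc(OC)c2c(c1)[C@H](CO[Si](C(C)C)(C(C)C)C(C)C)[C@@H](c1ccc(O[Si](C(C)C)(C(C)C)C(C)C)c(OC)c1)O2 | intermediate
20 | unit B–CH2OH | OCc1cc(OC)c2c(c1)[C@H](CO[Si](C(C)C)(C(C)C)C(C)C)[C@@H](c1ccc(O[Si](C(C)C)(C(C)C)C(C)C)c(OC)c1)O2 | intermediate
21 | unit B–CHO | O=Cc1cc(OC)c2c(c1)[C@H](CO[Si](C(C)C)(C(C)C)C(C)C)[C@@H](c1ccc(O[Si](C(C)C)(C(C)C)C(C)C)c(OC)c1)O2 | intermediate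
22 | (4R)-4-benzyl-3-[(2R,3R)-2-[2-(benzyloxy)-3-methoxy-5-(methoxycarbonyl)phenyl]-3-hydroxy-3-(unit B)propanoyl]-1,3-oxazolidin-2-one | O=C(N1[C@H](Cc2ccccc2)COC1=O)[C@H](c1cc(C(=O)OC)cc(OC)c1OCc1ccccc1)[C@@H](O)c1cc(OC)c2c(c1)[C@H](CO[Si](C(C)C)(C(C)C)C(C)C)[C@@H](c1ccc(O[Si](C(C)C)(C(C)C)C(C)C)c(OC)c1)O2 | intermediate
23 | methyl 4-(benzyloxy)-3-[(1R,2S)-1,3-dihydroxy-1-(unit B)propan-2-yl]-5-methoxybenzoate | OC[C@H](c1cc(C(=O)OC)cc(OC)c1OCc1ccccc1)[C@@H](O)c1cc(OC)c2c(c1)[C@H](CO[Si](C(C)C)(C(C)C)C(C)C)[C@@H](c1ccc(O[Si](C(C)C)(C(C)C)C(C)C)c(OC)c1)O2 | intermediate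
24 | methyl 3-[(1R,2S)-1,3-dihydroxy-1-(unit B)propan-2-yl]-4-hydroxy-5-methoxybenzoate | OC[C@H](c1cc(C(=O)OC)cc(OC)c1O)[C@@H](O)c1cc(OC)c2c(c1)[C@H](CO[Si](C(C)C)(C(C)C)C(C)C)[C@@H](c1ccc(O[Si](C(C)C)(C(C)C)C(C)C)c(OC)c1)O2 | intermediate
25 | methyl (2R,3S)-3-(hydroxymethyl)-7-methoxy-2-(unit B)-2,3-dihydro-1-benzofuran-5-carboxylate | COC(=O)c1cc(OC)c2c(c1)[C@@H](CO)[C@H](c1cc(OC)c3c(c1)[C@H](CO[Si](C(C)C)(C(C)C)C(C)C)[C@@H](c1ccc(O[Si](C(C)C)(C(C)C)C(C)C)c(OC)c1)O3)O2 | intermediate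
26 | unit AB–CO2Me | COC(=O)c1cc(OC)c2c(c1)[C@@H](CO[Si](C(C)C)(C(C)C)C(C)C)[C@H](c1cc(OC)c3c(c1)[C@H](CO[Si](C(C)C)(C(C)C)C(C)C)[C@@H](c1ccc(O[Si](C(C)C)(C(C)C)C(C)C)c(OC)c1)O3)O2 | intermediate
27 | unit AB–CH2OH | OCc1cc(OC)c2c(c1)[C@@H](CO[Si](C(C)C)(C(C)C)C(C)C)[C@H](c1cc(OC)c3c(c1)[C@H](CO[Si](C(C)C)(C(C)C)C(C)C)[C@@H](c1ccc(O[Si](C(C)C)(C(C)C)C(C)C)c(OC)c1)O3)O2 | intermediate
28 | unit AB–CHO | O=Cc1cc(OC)c2c(c1)[C@@H](CO[Si](C(C)C)(C(C)C)C(C)C)[C@H](c1cc(OC)c3c(c1)[C@H](CO[Si](C(C)C)(C(C)C)C(C)C)[C@@H](c1ccc(O[Si](C(C)C)(C(C)C)C(C)C)c(OC)c1)O3)O2 | intermediate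
29 | dihydroferulic acid | COc1cc(CCC(=O)O)ccc1O | starting material
30 | triisopropylsilyl 3-Ar-propanoate | COc1cc(CCC(=O)O[Si](C(C)C)(C(C)C)C(C)C)ccc1O[Si](C(C)C)(C(C)C)C(C)C | intermediate
31 | 3-Ar-propanoic acid | COc1cc(CCC(=O)O)ccc1O[Si](C(C)C)(C(C)C)C(C)C | intermediate
32 | mixed pivalic anhydride of acid 31 | COc1cc(CCC(=O)OC(=O)C(C)(C)C)ccc1O[Si](C(C)C)(C(C)C)C(C)C | intermediate
33 | (4S)-4-benzyl-3-(3-Ar-propanoyl)-1,3-oxazolidin-2-one | COc1cc(CCC(=O)N2[C@@H](Cc3ccccc3)COC2=O)ccc1O[Si](C(C)C)(C(C)C)C(C)C | intermediate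
34 | tert-butyl bromoacetate | CC(C)(C)OC(=O)CBr | starting material
35 | tert-butyl (3R)-4-[(4S)-4-benzyl-2-oxo-1,3-oxazolidin-3-yl]-3-(Ar-methyl)-4-oxobutanoate | COc1cc(C[C@H](CC(=O)OC(C)(C)C)C(=O)N2[C@@H](Cc3ccccc3)COC2=O)ccc1O[Si](C(C)C)(C(C)C)C(C)C | intermediate
36 | tert-butyl (3R)-4-hydroxy-3-(Ar-methyl)butanoate | COc1cc(C[C@H](CC(=O)OC(C)(C)C)CO)ccc1O[Si](C(C)C)(C(C)C)C(C)C | intermediate
37 | tert-butyl (3R)-3-(Ar-methyl)-4-(pivaloyloxy)butanoate | COc1cc(C[C@H](CC(=O)OC(C)(C)C)COC(=O)C(C)(C)C)ccc1O[Si](C(C)C)(C(C)C)C(C)C | intermediate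
38 | (3R)-3-(Ar-methyl)-4-(pivaloyloxy)butanoic acid | COc1cc(C[C@H](CC(=O)O)COC(=O)C(C)(C)C)ccc1O[Si](C(C)C)(C(C)C)C(C)C | intermediate
39 | mixed pivalic anhydride of acid 38 | COc1cc(C[C@H](CC(=O)OC(=O)C(C)(C)C)COC(=O)C(C)(C)C)ccc1O[Si](C(C)C)(C(C)C)C(C)C | intermediate
40 | (4R)-4-benzyl-3-[(3R)-3-(Ar-methyl)-4-(pivaloyloxy)butanoyl]-1,3-oxazolidin-2-one | COc1cc(C[C@H](CC(=O)N2[C@H](Cc3ccccc3)COC2=O)COC(=O)C(C)(C)C)ccc1O[Si](C(C)C)(C(C)C)C(C)C | intermediate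
41 | O-trimethylsilyl ether of 42 | COc1cc(C[C@@H](COC(=O)C(C)(C)C)[C@H](C(=O)N2[C@H](Cc3ccccc3)COC2=O)[C@@H](O[Si](C)(C)C)c2cc(OC)c3c(c2)[C@@H](CO[Si](C(C)C)(C(C)C)C(C)C)[C@H](c2cc(OC)c4c(c2)[C@H](CO[Si](C(C)C)(C(C)C)C(C)C)[C@@H](c2ccc(O[Si](C(C)C)(C(C)C)C(C)C)c(OC)c2)O4)O3)ccc1O[Si](C(C)C)(C(C)C)C(C)C | intermediate
42 | (4R)-4-benzyl-3-[(2S,3R)-3-hydroxy-3-(unit AB)-2-[(2R)-1-Ar-3-(pivaloyloxy)propan-2-yl]propanoyl]-1,3-oxazolidin-2-one | COc1cc(C[C@@H](COC(=O)C(C)(C)C)[C@H](C(=O)N2[C@H](Cc3ccccc3)COC2=O)[C@@H](O)c2cc(OC)c3c(c2)[C@@H](CO[Si](C(C)C)(C(C)C)C(C)C)[C@H](c2cc(OC)c4c(c2)[C@H](CO[Si](C(C)C)(C(C)C)C(C)C)[C@@H](c2ccc(O[Si](C(C)C)(C(C)C)C(C)C)c(OC)c2)O4)O3)ccc1O[Si](C(C)C)(C(C)C)C(C)C | intermediate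
43 | (2R,3R,4R)-4-hydroxy-3-(hydroxymethyl)-4-(unit AB)-2-(Ar-methyl)butyl pivalate | COc1cc(C[C@@H](COC(=O)C(C)(C)C)[C@H](CO)[C@@H](O)c2cc(OC)c3c(c2)[C@@H](CO[Si](C(C)C)(C(C)C)C(C)C)[C@H](c2cc(OC)c4c(c2)[C@H](CO[Si](C(C)C)(C(C)C)C(C)C)[C@@H](c2ccc(O[Si](C(C)C)(C(C)C)C(C)C)c(OC)c2)O4)O3)ccc1O[Si](C(C)C)(C(C)C)C(C)C | intermediate
44 | (2R,3R,4R)-4-hydroxy-4-(unit AB)-2-(Ar-methyl)-3-(TIPSO-methyl)butyl pivalate | COc1cc(C[C@@H](COC(=O)C(C)(C)C)[C@H](CO[Si](C(C)C)(C(C)C)C(C)C)[C@@H](O)c2cc(OC)c3c(c2)[C@@H](CO[Si](C(C)C)(C(C)C)C(C)C)[C@H](c2cc(OC)c4c(c2)[C@H](CO[Si](C(C)C)(C(C)C)C(C)C)[C@@H](c2ccc(O[Si](C(C)C)(C(C)C)C(C)C)c(OC)c2)O4)O3)ccc1O[Si](C(C)C)(C(C)C)C(C)C | intermediate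
45 | (1R,2R,3R)-1-(unit AB)-3-(Ar-methyl)-2-(TIPSO-methyl)butane-1,4-diol | COc1cc(C[C@@H](CO)[C@H](CO[Si](C(C)C)(C(C)C)C(C)C)[C@@H](O)c2cc(OC)c3c(c2)[C@@H](CO[Si](C(C)C)(C(C)C)C(C)C)[C@H](c2cc(OC)c4c(c2)[C@H](CO[Si](C(C)C)(C(C)C)C(C)C)[C@@H](c2ccc(O[Si](C(C)C)(C(C)C)C(C)C)c(OC)c2)O4)O3)ccc1O[Si](C(C)C)(C(C)C)C(C)C | intermediate
46 | (2R,3R,4R)-4-hydroxy-4-(unit AB)-2-(Ar-methyl)-3-(TIPSO-methyl)butyl 4-methylbenzenesulfonate | COc1cc(C[C@@H](COS(=O)(=O)c2ccc(C)cc2)[C@H](CO[Si](C(C)C)(C(C)C)C(C)C)[C@@H](O)c2cc(OC)c3c(c2)[C@@H](CO[Si](C(C)C)(C(C)C)C(C)C)[C@H](c2cc(OC)c4c(c2)[C@H](CO[Si](C(C)C)(C(C)C)C(C)C)[C@@H](c2ccc(O[Si](C(C)C)(C(C)C)C(C)C)c(OC)c2)O4)O3)ccc1O[Si](C(C)C)(C(C)C)C(C)C | intermediate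
47 | (2R,3R,4R)-2-(unit AB)-4-(Ar-methyl)-3-(TIPSO-methyl)oxolane | COc1cc(C[C@H]2CO[C@@H](c3cc(OC)c4c(c3)[C@@H](CO[Si](C(C)C)(C(C)C)C(C)C)[C@H](c3cc(OC)c5c(c3)[C@H](CO[Si](C(C)C)(C(C)C)C(C)C)[C@@H](c3ccc(O[Si](C(C)C)(C(C)C)C(C)C)c(OC)c3)O5)O4)[C@H]2CO[Si](C(C)C)(C(C)C)C(C)C)ccc1O[Si](C(C)C)(C(C)C)C(C)C | intermediate
48 | CNP0395728.1 | COc1cc(C[C@H]2CO[C@@H](c3cc(OC)c4c(c3)[C@@H](CO)[C@H](c3cc(OC)c5c(c3)[C@H](CO)[C@@H](c3ccc(O)c(OC)c3)O5)O4)[C@H]2CO)ccc1O | target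

## Step count and risk

Total step count: 36. Longest linear sequence: 27 steps (1–7, 10–16, 17–23, 31–36).

Most likely to fail, step 31 (anti-aldol with a hindered, β-branched imide and an electron-rich aldehyde; rate and diastereoselectivity are uncertain). The fallback sets out from acid 38 (with auxiliary 9 and aldehyde 28) and comes back at 44. Acid 38 is attached to 9 by the mixed-anhydride protocol of step 30 (through 39) to give the (4S)-imide F1. Its Bu2BOTf/i-Pr2NEt Evans syn aldol with 28, a closed chair process that tolerates bulky α-substituents, gives the (2S,3S)-syn adduct F2, which has the correct C8 but the epimeric C7. LiBH4 gives the 7-epi diol F3, and TIPSCl/imidazole gives its primary silyl ether F4. Dess–Martin periodinane with NaHCO3 gives the aryl ketone F5. Catalyst-controlled reduction with 3,3-diphenyl-1-methyltetrahydro-1H,3H-pyrrolo[1,2-c][1,3,2]oxazaborole (Me-CBS, whichever enantiomer leads to the correct C7) and BH3·SMe2 at −30 °C, the aryl group acting as the large substituent, then gives the (7R)-alcohol 44.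

Second, step 20 (Lewis-acid cyclisation in the presence of the acid-labile coumaran of unit B and three silyl ethers; the same concern applies to a lesser degree to step 13). The fallback sets out from aldehyde 21 and imide 10 and comes back at 26, avoiding acid altogether. MgCl2/Et3N/Me3SiCl anti-aldol of 10 with 21 gives the O-trimethylsilyl anti adduct F6, and brief dilute HCl gives the free (2R,3S) anti-aldol F7, which has the same α-centre as 22 but the epimeric carbinol. LiBH4 gives the anti diol F8, TIPSCl/imidazole the primary silyl ether F9, and hydrogenolysis the phenol F10. A Mitsunobu etherification (PPh3, diisopropyl azodicarboxylate, THF, 0 °C) then closes the furan ring with inversion at the carbinol under neutral conditions to give 26 directly; any SN1 leakage also leads to the trans isomer.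

Third, step 35 (closure to the congested all-cis oxolane; competing sulfonylation of the benzylic alcohol would invert C7). The fallback sets out from 45 and comes back at 47. Oxidation with 2,2,6,6-tetramethylpiperidin-1-oxyl (cat.) and PhI(OAc)2 in CH2Cl2 attacks only the primary C9' alcohol and carries the resulting lactol on to the γ-lactone F11. i-Bu2AlH at −78 °C gives the lactol F12, and Et3SiH/BF3·OEt2 at −78 °C reduces its oxocarbenium ion to 47. No bond at C7 is made or broken in this sequence.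

## Further compounds

F1 | step 31 | (4S)-4-benzyl-3-[(3R)-3-(Ar-methyl)-4-(pivaloyloxy)butanoyl]-1,3-oxazolidin-2-one | COc1cc(C[C@H](CC(=O)N2[C@@H](Cc3ccccc3)COC2=O)COC(=O)C(C)(C)C)ccc1O[Si](C(C)C)(C(C)C)C(C)C
F2 | step 31 | (4S)-4-benzyl-3-[(2S,3S)-3-hydroxy-3-(unit AB)-2-[(2R)-1-Ar-3-(pivaloyloxy)propan-2-yl]propanoyl]-1,3-oxazolidin-2-one | COc1cc(C[C@@H](COC(=O)C(C)(C)C)[C@H](C(=O)N2[C@@H](Cc3ccccc3)COC2=O)[C@H](O)c2cc(OC)c3c(c2)[C@@H](CO[Si](C(C)C)(C(C)C)C(C)C)[C@H](c2cc(OC)c4c(c2)[C@H](CO[Si](C(C)C)(C(C)C)C(C)C)[C@@H](c2ccc(O[Si](C(C)C)(C(C)C)C(C)C)c(OC)c2)O4)O3)ccc1O[Si](C(C)C)(C(C)C)C(C)C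
F3 | step 31 | (2R,3R,4S)-4-hydroxy-3-(hydroxymethyl)-4-(unit AB)-2-(Ar-methyl)butyl pivalate | COc1cc(C[C@@H](COC(=O)C(C)(C)C)[C@H](CO)[C@H](O)c2cc(OC)c3c(c2)[C@@H](CO[Si](C(C)C)(C(C)C)C(C)C)[C@H](c2cc(OC)c4c(c2)[C@H](CO[Si](C(C)C)(C(C)C)C(C)C)[C@@H](c2ccc(O[Si](C(C)C)(C(C)C)C(C)C)c(OC)c2)O4)O3)ccc1O[Si](C(C)C)(C(C)C)C(C)C
F4 | step 31 | (2R,3R,4S)-4-hydroxy-4-(unit AB)-2-(Ar-methyl)-3-(TIPSO-methyl)butyl pivalate | COc1cc(C[C@@H](COC(=O)C(C)(C)C)[C@H](CO[Si](C(C)C)(C(C)C)C(C)C)[C@H](O)c2cc(OC)c3c(c2)[C@@H](CO[Si](C(C)C)(C(C)C)C(C)C)[C@H](c2cc(OC)c4c(c2)[C@H](CO[Si](C(C)C)(C(C)C)C(C)C)[C@@H](c2ccc(O[Si](C(C)C)(C(C)C)C(C)C)c(OC)c2)O4)O3)ccc1O[Si](C(C)C)(C(C)C)C(C)C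
F5 | step 31 | (2R,3R)-4-oxo-4-(unit AB)-2-(Ar-methyl)-3-(TIPSO-methyl)butyl pivalate | COc1cc(C[C@@H](COC(=O)C(C)(C)C)[C@H](CO[Si](C(C)C)(C(C)C)C(C)C)C(=O)c2cc(OC)c3c(c2)[C@@H](CO[Si](C(C)C)(C(C)C)C(C)C)[C@H](c2cc(OC)c4c(c2)[C@H](CO[Si](C(C)C)(C(C)C)C(C)C)[C@@H](c2ccc(O[Si](C(C)C)(C(C)C)C(C)C)c(OC)c2)O4)O3)ccc1O[Si](C(C)C)(C(C)C)C(C)C
F6 | step 20 | (4S)-4-benzyl-3-[(2R,3S)-2-[2-(benzyloxy)-3-methoxy-5-(methoxycarbonyl)phenyl]-3-(trimethylsilyloxy)-3-(unit B)propanoyl]-1,3-oxazolidin-2-one | O=C(N1[C@@H](Cc2ccccc2)COC1=O)[C@H](c1cc(C(=O)OC)cc(OC)c1OCc1ccccc1)[C@H](O[Si](C)(C)C)c1cc(OC)c2c(c1)[C@H](CO[Si](C(C)C)(C(C)C)C(C)C)[C@@H](c1ccc(O[Si](C(C)C)(C(C)C)C(C)C)c(OC)c1)O2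
F7 | step 20 | (4S)-4-benzyl-3-[(2R,3S)-2-[2-(benzyloxy)-3-methoxy-5-(methoxycarbonyl)phenyl]-3-hydroxy-3-(unit B)propanoyl]-1,3-oxazolidin-2-one | O=C(N1[C@@H](Cc2ccccc2)COC1=O)[C@H](c1cc(C(=O)OC)cc(OC)c1OCc1ccccc1)[C@H](O)c1cc(OC)c2c(c1)[C@H](CO[Si](C(C)C)(C(C)C)C(C)C)[C@@H](c1ccc(O[Si](C(C)C)(C(C)C)C(C)C)c(OC)c1)O2
F8 | step 20 | methyl 4-(benzyloxy)-3-[(1S,2S)-1,3-dihydroxy-1-(unit B)propan-2-yl]-5-methoxybenzoate | OC[C@H](c1cc(C(=O)OC)cc(OC)c1OCc1ccccc1)[C@H](O)c1cc(OC)c2c(c1)[C@H](CO[Si](C(C)C)(C(C)C)C(C)C)[C@@H](c1ccc(O[Si](C(C)C)(C(C)C)C(C)C)c(OC)c1)O2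
F9 | step 20 | methyl 4-(benzyloxy)-3-[(1S,2S)-1-hydroxy-1-(unit B)-3-(TIPSO)propan-2-yl]-5-methoxybenzoate | CC(C)[Si](C(C)C)(C(C)C)OC[C@H](c1cc(C(=O)OC)cc(OC)c1OCc1ccccc1)[C@H](O)c1cc(OC)c2c(c1)[C@H](CO[Si](C(C)C)(C(C)C)C(C)C)[C@@H](c1ccc(O[Si](C(C)C)(C(C)C)C(C)C)c(OC)c1)O2
F10 | step 20 | methyl 4-hydroxy-3-[(1S,2S)-1-hydroxy-1-(unit B)-3-(TIPSO)propan-2-yl]-5-methoxybenzoate | CC(C)[Si](C(C)C)(C(C)C)OC[C@H](c1cc(C(=O)OC)cc(OC)c1O)[C@H](O)c1cc(OC)c2c(c1)[C@H](CO[Si](C(C)C)(C(C)C)C(C)C)[C@@H](c1ccc(O[Si](C(C)C)(C(C)C)C(C)C)c(OC)c1)O2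
F11 | step 35 | (3R,4R,5R)-5-(unit AB)-3-(Ar-methyl)-4-(TIPSO-methyl)oxolan-2-one | COc1cc(C[C@H]2C(=O)O[C@@H](c3cc(OC)c4c(c3)[C@@H](CO[Si](C(C)C)(C(C)C)C(C)C)[C@H](c3cc(OC)c5c(c3)[C@H](CO[Si](C(C)C)(C(C)C)C(C)C)[C@@H](c3ccc(O[Si](C(C)C)(C(C)C)C(C)C)c(OC)c3)O5)O4)[C@H]2CO[Si](C(C)C)(C(C)C)C(C)C)ccc1O[Si](C(C)C)(C(C)C)C(C)C
F12 | step 35 | (3R,4R,5R)-5-(unit AB)-3-(Ar-methyl)-4-(TIPSO-methyl)oxolan-2-ol (anomer mixture) | COc1cc(C[C@H]2C(O)O[C@@H](c3cc(OC)c4c(c3)[C@@H](CO[Si](C(C)C)(C(C)C)C(C)C)[C@H](c3cc(OC)c5c(c3)[C@H](CO[Si](C(C)C)(C(C)C)C(C)C)[C@@H](c3ccc(O[Si](C(C)C)(C(C)C)C(C)C)c(OC)c3)O5)O4)[C@H]2CO[Si](C(C)C)(C(C)C)C(C)C)ccc1O[Si](C(C)C)(C(C)C)C(C)C
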